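**Assumption:** the target SMILES has no stereocentre and no stereodescriptor, so juglanin A is made as the achiral compound drawn and there is no configuration to set.

## Retrosynthetic overview

1. Juglanin A (9) ⇐ 8 by hydrogenation of C1=C2 and hydrogenolysis of a benzylic C7–OH.
2. 8 ⇐ 7 by ring-closing metathesis at C1=C2. The 15-membered ring is the only ring built and it is formed last.
3. 7 ⇐ aldehyde 5 + hex-5-en-2-one (aldol addition, C6–C7); 5 ⇐ 4 by allyl → propenyl isomerisation.
4. 4 ⇐ o-eugenol (1) + isovanillin (2). Ring B is oxidatively dearomatised to a masked o-benzoquinone, the isovanillin oxygen adds next to the ketal carbon, and loss of MeOH restores the arene. This forms the diaryl ether without an aryl halide or copper.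
5. Both benzene rings are purchased; ring B is broken and restored in step 1.

## Route

**Step 1**
Reactants: 1, 2-allyl-6-methoxyphenol (o-eugenol); 2, isovanillin (3-hydroxy-4-methoxybenzaldehyde)
Product: 4, 3-(4-allyl-3-hydroxy-2-methoxyphenoxy)-4-methoxybenzaldehyde, via non-isolated 3, 2-allyl-6,6-dimethoxycyclohexa-2,4-dien-1-one (one pot, counted as one step)
Conditions: PhI(OAc)2 (1.0 equiv), MeOH, −10 °C, 15 min; then 2 (3 equiv), K2CO3 (3 equiv), MeCN, −10 → 25 °C; then TsOH·H2O, 25 °C; aq. HCl work-up
Reagents that add atoms: methanol, CO (it supplies the second ketal OMe of 3; one of the two ketal OMe groups is lost again, so the OMe kept on ring B is statistically the original or the solvent-derived one). PhI(OAc)2 leaves no atoms.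
Why: Proposed new method: PhI(OAc)2/MeOH dearomatises the guaiacol ring of 1 to the o-quinone monoketal 3 (standard masked o-benzoquinone formation); the phenoxide of 2 then adds reversibly in 1,6-fashion at C5, the dienone terminus next to the ketal carbon (δ-attack gives the conjugated dienolate and is the usual site for heteroatom nucleophiles on 2,4-dienones, while β-carbon C3 adjoins the allyl-bearing α-carbon); the enol of the adduct loses MeOH from the ketal through an OH/OMe-stabilised arenium ion, restoring the arene with the new O-aryl group ortho to OMe and para to allyl; the closest known reaction type is Michael addition/re-aromatisation of N-, S- and C-nucleophiles on quinone monoketals (formal nucleophilic substitution of a guaiacol C–H).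

**Step 2**
Reactants: 4, 3-(4-allyl-3-hydroxy-2-methoxyphenoxy)-4-methoxybenzaldehyde
Product: 5, 3-{3-hydroxy-2-methoxy-4-[(E)-prop-1-en-1-yl]phenoxy}-4-methoxybenzaldehyde
Conditions: RuHCl(CO)(PPh3)3 (2 mol%), toluene, 80 °C
Reagents that add atoms: none
Why: Ru–H catalysed alkene isomerisation (hydrometalation/β-hydride elimination) moves the allyl double bond into conjugation with the arene, giving mainly the (E)-propenyl compound, while the aldehyde, free phenol and diaryl ether are inert.

**Step 3**
Reactants: 5, the propenyl aldehyde; 6, hex-5-en-2-one
Product: 7, rac-1-hydroxy-1-(3-{3-hydroxy-2-methoxy-4-[(E)-prop-1-en-1-yl]phenoxy}-4-methoxyphenyl)hept-6-en-3-one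
Conditions: 6 (2.5 equiv), LDA (2.5 equiv), THF, −78 °C; then 5 (phenol pre-deprotonated with LiHMDS, 1.0 equiv), −78 °C; AcOH quench at −78 °C
Reagents that add atoms: none beyond reactant 6 (CC(=O)CCC=C)
Why: Kinetic directed aldol addition, in which the less substituted (methyl-side) lithium enolate of 6 adds to the non-enolisable aldehyde and the cold quench stops at the β-hydroxy ketone; the new carbinol centre is racemic and is removed in step 5.

**Step 4**
Reactants: 7, the β-hydroxy ketone
Product: 8, the 15-membered meta,para-cyclophane in which the chain ArB–CH=CH–CH2–CH2–C(=O)–CH2–CH(OH)–ArA bridges the diaryl ether (racemic carbinol, C1=C2 as an E/Z mixture)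
Conditions: Grubbs II (10 mol%), CH2Cl2 or toluene (2 mM), 40–60 °C, Ar sparge (−propene)
Reagents that add atoms: none
Why: Ring-closing metathesis, in which Ru initiates on the terminal alkene and closes onto the propenylarene with loss of propene; the substrate is deliberately not the enone, because a 1-arylhepta-1,6-dien-3-one would instead close to cyclopentenone with loss of the styrene.

**Step 5**
Reactants: 8, the macrocyclic β-hydroxy ketone
Product: 9, juglanin A
Conditions: H2 (1 atm), 10% Pd/C, EtOAc–AcOH, cat. TFA, 25 °C
Reagents that add atoms: none (H2 adds hydrogen only)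
Why: Catalytic hydrogenation saturates C1=C2, and the p-methoxybenzylic alcohol is hydrogenolysed (directly or by acid dehydration to the enone and C=C reduction), while the dialkyl ketone, aryl ethers and phenol survive; no stereocentre remains.

## Compound list

1 | 2-allyl-6-methoxyphenol (o-eugenol) | C=CCc1cccc(OC)c1O | starting material
2 | isovanillin (3-hydroxy-4-methoxybenzaldehyde) | COc1ccc(C=O)cc1O | starting material
3 | 2-allyl-6,6-dimethoxycyclohexa-2,4-dien-1-one | C=CCC1=CC=CC(OC)(OC)C1=O | intermediate (not isolated)
4 | 3-(4-allyl-3-hydroxy-2-methoxyphenoxy)-4-methoxybenzaldehyde | COc1ccc(C=O)cc1Oc1ccc(CC=C)c(O)c1OC | intermediate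
5 | 3-{3-hydroxy-2-methoxy-4-[(E)-prop-1-en-1-yl]phenoxy}-4-methoxybenzaldehyde | COc1ccc(C=O)cc1Oc1ccc(/C=C/C)c(O)c1OC | intermediate
6 | hex-5-en-2-one | CC(=O)CCC=C | starting material
7 | rac-1-hydroxy-1-(3-{3-hydroxy-2-methoxy-4-[(E)-prop-1-en-1-yl]phenoxy}-4-methoxyphenyl)hept-6-en-3-one | COc1ccc(C(O)CC(=O)CCC=C)cc1Oc1ccc(/C=C/C)c(O)c1OC | intermediate
8 | macrocyclic β-hydroxy ketone (racemic carbinol, E/Z at C1=C2) | COc1ccc2C(O)CC(=O)CCC=Cc3ccc(Oc1c2)c(OC)c3O | intermediate
9 | juglanin A | COc1ccc2cc1Oc1ccc(c(O)c1OC)CCCCC(=O)CC2 | target

## Summary

Total steps: 5. Longest linear sequence: 5 (fully linear from 1; 2 and 6 are added directly).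

Steps most likely to fail:

1. **Step 1 (dearomative etherification).** The risks are attack at C3 instead of C5 (giving the isomer with O-aryl ortho to allyl), Diels–Alder dimerisation of 3, an unfavourable oxa-Michael equilibrium, and competing addition of methanol. The regiochemistry of 4 must be confirmed (NOE from the allyl CH2 to the adjacent ring-B proton). Fallback: make 4 by desymmetrising 2-methoxyresorcinol instead. Cu-catalysed mono-O-arylation with 3-bromo-4-methoxybenzaldehyde, O-allylation and aromatic Claisen rearrangement (only one ortho position is free) give the same 4 in three steps.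

2. **Step 4 (macro-RCM).** The risks are oligomerisation, Ru chelation by the ketone or phenol, and dehydration of 7 to the enone, which then undergoes the cyclopentenone-forming RCM. Fallback: move the ring-closing bond to C6–C7. Cross-metathesise 5 with 6 intermolecularly, close the ring by intramolecular aldol condensation at high dilution, then hydrogenate.

3. **Step 3 (aldol addition).** The risks are enolate regiochemistry, retro-aldol, and premature dehydration of the electron-rich benzylic alcohol. Fallback: run a Claisen–Schmidt condensation to the (E)-enone and reduce it chemoselectively in conjugate fashion (Stryker's reagent) to the saturated ketone before RCM; the final step is then a plain hydrogenation (one extra step).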